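**Retrosynthetic overview**

1. The target is an (S)-2,2-disubstituted 2,3,4,7-tetrahydrooxepine (ring: O1, quaternary C2, C3, C4, C5=C6, C7). Last disconnections: global fluoride unmasking, the p-coumarate ester, and the (E)-alkene of the side chain (Wittig on an aldehyde).
2. Key disconnection: O1–C7 together with C6–C1′ of the side chain. The allyl ether triad C5=C6–C7–O1 of the oxepine, with its carbon substituent on C6, is a terminal allene C5=C6=C7 in disguise, placed three carbons from the tertiary C2–OH. Divalent palladium closes the oxepine 7-endo by alkoxypalladation, and the C6–Pd bond picks up acrolein.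
3. C2 is set beforehand by a catalytic enantioselective Mukaiyama aldol (Cu(OTf)2/bis-oxazoline) between an allenyl α-keto ester and the enol silane of protected 2,5-dihydroxyacetophenone.
4. The keto ester comes from but-3-yn-1-ol (Crabbé allene homologation, bromide, Grignard addition to an oxalate).
5. Ring order: only one ring is made, the oxepine, in step 8; both arenes are bought.

Key step: step 8

Remark: the sense of induction in step 7 is taken over from pyruvate esters with the same catalyst (si-face attack on the copper-chelated 1,2-dicarbonyl, giving the (S)-carbinol; the CIP order O > CO2R > CH2C(O)Ar > CH2CH2R is the same in both series). The antipodal ligand would give the enantiomer.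

**Route**

Step 1
Reactants: 1 but-3-yn-1-ol
Product: 3 penta-3,4-dien-1-ol, via Mannich base 2 (not isolated)
Conditions: (CH2O)n, CuBr (0.5 equiv), iPr2NH (2 equiv), 1,4-dioxane, reflux
Reagents that add atoms: paraformaldehyde (as formaldehyde), C=O
Why: Crabbé homologation, in which the copper-mediated Mannich coupling gives the propargylic amine and a 1,5-hydride shift with loss of the imine should turn the terminal alkyne into the terminal allene.

Step 2
Reactants: 3 penta-3,4-dien-1-ol
Product: 4 5-bromopenta-1,2-diene
Conditions: CBr4, PPh3, CH2Cl2, 0 °C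
Reagents that add atoms: carbon tetrabromide, BrC(Br)(Br)Br
Why: Appel bromination of a primary alcohol under neutral conditions should leave the allene untouched.

Step 3
Reactants: 5 oxalyl chloride; 6 2-(trimethylsilyl)ethanol (2.1 equiv)
Product: 7 bis[2-(trimethylsilyl)ethyl] oxalate
Conditions: pyridine, CH2Cl2, 0 °C to rt
Reagents that add atoms: none
Why: Double acylation of a primary alcohol by an acid chloride should give the oxalate whose ester group can later be removed by fluoride.

Step 4
Reactants: 4 5-bromopenta-1,2-diene; 7 bis[2-(trimethylsilyl)ethyl] oxalate (1.5 equiv)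
Product: 9 2-(trimethylsilyl)ethyl 2-oxohepta-5,6-dienoate, via Grignard reagent 8 (not isolated)
Conditions: Mg, THF, rt; then added to 7, THF, −78 °C; aq NH4Cl
Reagents that add atoms: none
Why: Inverse addition of a Grignard reagent to a dialkyl oxalate at low temperature should stop at the α-keto ester, because the tetrahedral adduct survives until the quench.

Step 5
Reactants: 10 1-(2,5-dihydroxyphenyl)ethanone
Product: 11 1-[2,5-bis(tert-butyldimethylsilyloxy)phenyl]ethanone
Conditions: TBSCl (2.5 equiv), imidazole, DMF, 40 °C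
Reagents that add atoms: tert-butyldimethylsilyl chloride, CC(C)(C)[Si](C)(C)Cl
Why: Silylation of both phenols masks the hydroquinone with groups that the final fluoride step removes.

Step 6
Reactants: 11 1-[2,5-bis(tert-butyldimethylsilyloxy)phenyl]ethanone
Product: 12 {1-[2,5-bis(tert-butyldimethylsilyloxy)phenyl]vinyloxy}trimethylsilane
Conditions: TMSOTf, Et3N, CH2Cl2, 0 °C; used crude
Reagents that add atoms: trimethylsilyl triflate, C[Si](C)(C)OS(=O)(=O)C(F)(F)F
Why: Soft enolisation of the methyl ketone with TMSOTf and an amine base should give the only possible enol silane.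

Step 7
Reactants: 9 2-(trimethylsilyl)ethyl 2-oxohepta-5,6-dienoate; 12 the enol silane (1.2 equiv)
Product: 14 2-(trimethylsilyl)ethyl (S)-2-{2-[2,5-bis(tert-butyldimethylsilyloxy)phenyl]-2-oxoethyl}-2-hydroxyhepta-5,6-dienoate, via silyl ether 13 (not isolated)
Conditions: Cu(OTf)2 (10 mol %), (S,S)-tBu-box (11 mol %), THF, −78 °C; then 1 M HCl, THF, 0 °C
Reagents that add atoms: none
Why: Enantioselective Mukaiyama aldol addition to an α-keto ester, in which two-point chelation of the 1,2-dicarbonyl to the square-planar divalent copper bis-oxazoline complex shields the re face, so that si-face attack should set C2 as (S).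

Step 8
Reactants: 14 the (S)-allenyl aldol; 15 acrolein (5 equiv)
Product: 17 2-(trimethylsilyl)ethyl (S)-2-{2-[2,5-bis(tert-butyldimethylsilyloxy)phenyl]-2-oxoethyl}-6-(3-oxopropyl)-2,3,4,7-tetrahydrooxepine-2-carboxylate, via alkenylpalladium bromide 16 (not isolated)
Conditions: Pd(OAc)2 (5 mol %), LiBr (2 equiv), THF, rt
Reagents that add atoms: none
Why: Proposed new method: divalent palladium is expected to bind the terminal C6=C7 π bond of the allene and the tertiary C2–OH to add anti at the unsubstituted terminus C7, which closes the oxepine by O1–C7 bond formation and leaves an endocyclic alkenyl–palladium bond at C6 (16); insertion of acrolein into that bond and protonolysis of the resulting palladium enolate by the HBr set free in the ring closure, with bromide ligands holding back β-hydride elimination, should place the 3-oxopropyl group on C6 and release PdBr2 from 16 back into the catalytic cycle without any oxidant. The closest known reaction types are the PdCl2-catalysed 7-endo cyclizative coupling of γ-allenols with allyl bromide to 2,3,4,7-tetrahydrooxepines and the Pd(OAc)2/LiBr-catalysed heteropalladation of tethered allenes and alkynes that ends in conjugate addition to acrolein; the proposal joins the ring-closing mode of the first to the redox-neutral termination of the second. The single ring is closed in the 7-endo mode, and the C5=C6 double bond is formed inside the ring, so its geometry is fixed and no alkene isomer can arise. No stereocenter is formed and C2 is not touched, and the neutral medium avoids the retro-aldol cleavage that a basic etherification of this β-hydroxy ketone would risk. The selectivity needed is attack at C7 over 5-exo attack at C5 and carbon–carbon capture over simple protodepalladation; the first should be secured by palladium activating the unhindered terminal π bond and by the gem-disubstitution at C2, the second by the excess of acrolein and the halide-rich medium.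

Step 9
Reactants: 17 the oxepine aldehyde; 18 2-(triphenylphosphoranylidene)propanal
Product: 19 2-(trimethylsilyl)ethyl (S)-2-{2-[2,5-bis(tert-butyldimethylsilyloxy)phenyl]-2-oxoethyl}-6-[(E)-4-methyl-5-oxopent-3-en-1-yl]-2,3,4,7-tetrahydrooxepine-2-carboxylate
Conditions: toluene, 80 °C
Reagents that add atoms: none
Why: Wittig olefination with a stabilised formyl ylide should react only at the aliphatic aldehyde and give the (E)-2-methyl enal under thermodynamic control of the oxaphosphetane.

Step 10
Reactants: 19 the (E)-enal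
Product: 20 2-(trimethylsilyl)ethyl (S)-2-{2-[2,5-bis(tert-butyldimethylsilyloxy)phenyl]-2-oxoethyl}-6-[(E)-5-hydroxy-4-methylpent-3-en-1-yl]-2,3,4,7-tetrahydrooxepine-2-carboxylate
Conditions: NaBH4 (1 equiv), MeOH/CH2Cl2 (1:1), −78 °C; aq NH4Cl
Reagents that add atoms: none
Why: Chemoselective 1,2-reduction, since at −78 °C borohydride should reduce the aldehyde far faster than the hindered, donor-substituted aryl ketone and not at all the ester.

Step 11
Reactants: 21 (E)-4-hydroxycinnamic acid (p-coumaric acid)
Product: 23 (E)-3-[4-(tert-butyldimethylsilyloxy)phenyl]acrylic acid, via silyl ester 22 (not isolated)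
Conditions: TBSCl (2.2 equiv), imidazole, DMF, rt; then THF/H2O/AcOH, rt
Reagents that add atoms: tert-butyldimethylsilyl chloride, CC(C)(C)[Si](C)(C)Cl
Why: Exhaustive silylation followed by selective hydrolysis of the much more labile silyl ester should leave the phenol protected and the acid free.

Step 12
Reactants: 20 the allylic alcohol; 23 the protected coumaric acid
Product: 24 2-(trimethylsilyl)ethyl (S)-2-{2-[2,5-bis(tert-butyldimethylsilyloxy)phenyl]-2-oxoethyl}-6-[(E)-5-{(E)-3-[4-(tert-butyldimethylsilyloxy)phenyl]acryloyloxy}-4-methylpent-3-en-1-yl]-2,3,4,7-tetrahydrooxepine-2-carboxylate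
Conditions: DCC, DMAP (cat.), CH2Cl2, 0 °C to rt
Reagents that add atoms: none
Why: Steglich esterification of an unhindered primary allylic alcohol, the only free hydroxyl in the molecule, proceeds without touching either alkene geometry.

Step 13
Reactants: 24 the fully protected target
Product: 25 (S)-2-[2-(2,5-dihydroxyphenyl)-2-oxoethyl]-6-{(E)-5-[(E)-3-(4-hydroxyphenyl)acryloyloxy]-4-methylpent-3-en-1-yl}-2,3,4,7-tetrahydrooxepine-2-carboxylic acid
Conditions: TBAF (5 equiv), THF, 0 °C to rt, argon; then AcOH
Reagents that add atoms: none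
Why: Fluoride should cleave the three aryl silyl ethers and fragment the 2-(trimethylsilyl)ethyl ester (loss of ethene) in one operation, while the allylic coumarate and both alkenes should be left intact.

**Compound list**

1 | but-3-yn-1-ol | C#CCCO | starting material
2 | 5-(diisopropylamino)pent-3-yn-1-ol | CC(C)N(CC#CCCO)C(C)C | intermediate
3 | penta-3,4-dien-1-ol | C=C=CCCO | intermediate
4 | 5-bromopenta-1,2-diene | C=C=CCCBr | intermediate
5 | oxalyl chloride | O=C(Cl)C(=O)Cl | starting material
6 | 2-(trimethylsilyl)ethanol | C[Si](C)(C)CCO | starting material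
7 | bis[2-(trimethylsilyl)ethyl] oxalate | C[Si](C)(C)CCOC(=O)C(=O)OCC[Si](C)(C)C | intermediate
8 | penta-3,4-dienylmagnesium bromide | C=C=CCC[Mg]Br | intermediate
9 | 2-(trimethylsilyl)ethyl 2-oxohepta-5,6-dienoate | C=C=CCCC(=O)C(=O)OCC[Si](C)(C)C | intermediate
10 | 1-(2,5-dihydroxyphenyl)ethanone | CC(=O)c1cc(O)ccc1O | starting material
11 | 1-[2,5-bis(tert-butyldimethylsilyloxy)phenyl]ethanone | CC(=O)c1cc(O[Si](C)(C)C(C)(C)C)ccc1O[Si](C)(C)C(C)(C)C | intermediate
12 | {1-[2,5-bis(tert-butyldimethylsilyloxy)phenyl]vinyloxy}trimethylsilane | C=C(O[Si](C)(C)C)c1cc(O[Si](C)(C)C(C)(C)C)ccc1O[Si](C)(C)C(C)(C)C | intermediate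
13 | trimethylsilyl ether of the (S)-aldol 14 | C=C=CCC[C@](O[Si](C)(C)C)(CC(=O)c1cc(O[Si](C)(C)C(C)(C)C)ccc1O[Si](C)(C)C(C)(C)C)C(=O)OCC[Si](C)(C)C | intermediate
14 | 2-(trimethylsilyl)ethyl (S)-2-{2-[2,5-bis(tert-butyldimethylsilyloxy)phenyl]-2-oxoethyl}-2-hydroxyhepta-5,6-dienoate | C=C=CCC[C@](O)(CC(=O)c1cc(O[Si](C)(C)C(C)(C)C)ccc1O[Si](C)(C)C(C)(C)C)C(=O)OCC[Si](C)(C)C | intermediate
15 | acrolein | C=CC=O | starting material
16 | bromo(oxepin-6-yl)palladium species (C6–Pd, other ligands omitted) | Br[Pd]C1=CCC[C@](CC(=O)c2cc(O[Si](C)(C)C(C)(C)C)ccc2O[Si](C)(C)C(C)(C)C)(C(=O)OCC[Si](C)(C)C)OC1 | intermediate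
17 | (S)-6-(3-oxopropyl)-2,3,4,7-tetrahydrooxepine aldehyde | O=CCCC1=CCC[C@](CC(=O)c2cc(O[Si](C)(C)C(C)(C)C)ccc2O[Si](C)(C)C(C)(C)C)(C(=O)OCC[Si](C)(C)C)OC1 | intermediate
18 | 2-(triphenylphosphoranylidene)propanal | CC(C=O)=P(c1ccccc1)(c1ccccc1)c1ccccc1 | starting material
19 | (S)-6-[(E)-4-methyl-5-oxopent-3-en-1-yl] enal | C/C(C=O)=C\CCC1=CCC[C@](CC(=O)c2cc(O[Si](C)(C)C(C)(C)C)ccc2O[Si](C)(C)C(C)(C)C)(C(=O)OCC[Si](C)(C)C)OC1 | intermediate
20 | (S)-6-[(E)-5-hydroxy-4-methylpent-3-en-1-yl] allylic alcohol | C/C(CO)=C\CCC1=CCC[C@](CC(=O)c2cc(O[Si](C)(C)C(C)(C)C)ccc2O[Si](C)(C)C(C)(C)C)(C(=O)OCC[Si](C)(C)C)OC1 | intermediate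
21 | (E)-4-hydroxycinnamic acid | O=C(O)/C=C/c1ccc(O)cc1 | starting material
22 | tert-butyldimethylsilyl (E)-3-[4-(tert-butyldimethylsilyloxy)phenyl]acrylate | CC(C)(C)[Si](C)(C)OC(=O)/C=C/c1ccc(O[Si](C)(C)C(C)(C)C)cc1 | intermediate
23 | (E)-3-[4-(tert-butyldimethylsilyloxy)phenyl]acrylic acid | O=C(O)/C=C/c1ccc(O[Si](C)(C)C(C)(C)C)cc1 | intermediate
24 | fully protected target (three aryl silyl ethers, 2-(trimethylsilyl)ethyl ester) | C/C(=C\CCC1=CCC[C@](CC(=O)c2cc(O[Si](C)(C)C(C)(C)C)ccc2O[Si](C)(C)C(C)(C)C)(C(=O)OCC[Si](C)(C)C)OC1)COC(=O)/C=C/c1ccc(O[Si](C)(C)C(C)(C)C)cc1 | intermediate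
25 | CNP0602535.2, (S)-2-[2-(2,5-dihydroxyphenyl)-2-oxoethyl]-6-{(E)-5-[(E)-3-(4-hydroxyphenyl)acryloyloxy]-4-methylpent-3-en-1-yl}-2,3,4,7-tetrahydrooxepine-2-carboxylic acid | C/C(=C\CCC1=CCC[C@](CC(=O)c2cc(O)ccc2O)(C(=O)O)OC1)COC(=O)/C=C/c1ccc(O)cc1 | target

**Step count**

Total: 13 steps. Longest linear sequence: 9 steps (steps 1, 2, 4, 7, 8, 9, 10, 12, 13).

**Steps most likely to fail**

Step 8 (proposed new method). The ring closure may take the 5-exo course at C5, the alkenylpalladium may be protonated before acrolein inserts, or bromide may add to the allene instead of the hydroxyl. The fallback uses known chemistry and sets out from 14. PdCl2 (5 mol %) with allyl bromide (5 equiv) in DMF at rt, the established 7-endo cyclizative coupling of γ-allenols, should give the 6-allyl tetrahydrooxepine F1. Hydroboration of its terminal alkene with 9-BBN (1.1 equiv, THF, 0 °C) should give the B-alkyl borane F2 (not isolated), which NaBO3·4H2O in THF/H2O oxidises to the primary alcohol F3. Dess–Martin periodinane with NaHCO3 in CH2Cl2 then gives the aldehyde, and the route is rejoined at 17.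

Step 10. Hydride may also be delivered to the aryl ketone, or the enal may be reduced in the conjugate sense. The fallback sets out from 19 and replaces the selective reduction by a redox detour that needs no selectivity between the carbonyl groups. NaBH4/CeCl3·7H2O in MeOH at 0 °C should reduce both the aldehyde and the ketone to the diol F4 (mixture of epimers at the benzylic carbinol). The unhindered primary allylic alcohol is then esterified selectively with 23 (1 equiv, DCC, DMAP, CH2Cl2, 0 °C) to the hydroxy ester F5. Dess–Martin periodinane oxidises the remaining benzylic alcohol back to the ketone, and the route is rejoined at 24.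

Step 13. The basic fluoride medium may trigger β-elimination of the ring oxygen from the enolised aryl ketone (opening of the oxepine, which would also erase C2), air oxidation of the liberated hydroquinone, or cleavage of the allylic coumarate. The fallback sets out from 24 and unmasks the molecule in two acidic stages. HF·pyridine buffered with pyridine in THF (0 °C to rt) should remove the three aryl silyl groups and give the triphenol 2-(trimethylsilyl)ethyl ester F6. TFA/CH2Cl2 (1:4, 0 °C) then cleaves the ester by acid-induced β-silyl fragmentation, and the route is rejoined at 25.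

**Further compounds**

F1 | step 8 | 2-(trimethylsilyl)ethyl (S)-6-allyl-2-{2-[2,5-bis(tert-butyldimethylsilyloxy)phenyl]-2-oxoethyl}-2,3,4,7-tetrahydrooxepine-2-carboxylate | C=CCC1=CCC[C@](CC(=O)c2cc(O[Si](C)(C)C(C)(C)C)ccc2O[Si](C)(C)C(C)(C)C)(C(=O)OCC[Si](C)(C)C)OC1
F2 | step 8 | B-alkyl-9-borabicyclo[3.3.1]nonane adduct of F1 (boron on the terminal carbon) | C1CC2CCCC(C1)B2CCCC1=CCC[C@](CC(=O)c2cc(O[Si](C)(C)C(C)(C)C)ccc2O[Si](C)(C)C(C)(C)C)(C(=O)OCC[Si](C)(C)C)OC1
F3 | step 8 | 2-(trimethylsilyl)ethyl (S)-2-{2-[2,5-bis(tert-butyldimethylsilyloxy)phenyl]-2-oxoethyl}-6-(3-hydroxypropyl)-2,3,4,7-tetrahydrooxepine-2-carboxylate | OCCCC1=CCC[C@](CC(=O)c2cc(O[Si](C)(C)C(C)(C)C)ccc2O[Si](C)(C)C(C)(C)C)(C(=O)OCC[Si](C)(C)C)OC1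
F4 | step 10 | diol from full reduction of 19 (benzylic carbinol as a mixture of epimers) | C/C(CO)=C\CCC1=CCC[C@](CC(O)c2cc(O[Si](C)(C)C(C)(C)C)ccc2O[Si](C)(C)C(C)(C)C)(C(=O)OCC[Si](C)(C)C)OC1
F5 | step 10 | primary coumarate of F4 with free benzylic alcohol | C/C(=C\CCC1=CCC[C@](CC(O)c2cc(O[Si](C)(C)C(C)(C)C)ccc2O[Si](C)(C)C(C)(C)C)(C(=O)OCC[Si](C)(C)C)OC1)COC(=O)/C=C/c1ccc(O[Si](C)(C)C(C)(C)C)cc1
F6 | step 13 | 2-(trimethylsilyl)ethyl ester of the target (all three phenols free) | C/C(=C\CCC1=CCC[C@](CC(=O)c2cc(O)ccc2O)(C(=O)OCC[Si](C)(C)C)OC1)COC(=O)/C=C/c1ccc(O)cc1
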